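**Plan**

1. Retrosynthesis: after removal of the benzyl and silyl ethers, ring C of unit E (the flavan-3-ol with the 3,4-dihydroxyphenyl ring) is opened at O1–C2, the C2–aryl bond is cut back to a dihydrocoumarin carbonyl, and that lactone is cut at C3–C4 and at O1–C2(=O).
2. Enabling feature: C4 of unit E is a diarylmethine lying ortho to the ring A oxygen O1 and next to the oxygen-bearing C3. That is the imprint of a glycolate enolate adding to an ortho-quinone methide whose methide carbon already carries C6 of unit T (the flavan-3,4-diol).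
3. Unit T is cut the same way at O1–C2 and C2–aryl, and at C3–C4 by a glycolate aldol; its C6 is joined to the ring A aldehyde of the future unit E.
4. Forward order: ring C of unit T (aldol, aryl ketone, reduction, Mitsunobu closure), C6 bromination and addition to the salicylaldehyde, sulfone, lactone ring C of unit E by carbene-catalysed annulation, then lactone opening, aryl ketone, reduction, Mitsunobu reclosure and deprotection.
5. Stereochemistry: C3/C4 of unit T come from an auxiliary-controlled anti glycolate aldol; both C2 centres come from chelation-controlled Zn(BH4)2 reduction followed by Mitsunobu inversion; C4 of unit E comes from the chiral carbene and C3 from base equilibration to the 3,4-trans lactone.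

Key step: step 15

Assumption: the auxiliary of step 4 and the carbene precatalyst of step 15 are written as the antipodes expected to give the configurations drawn; if a model reaction shows the opposite sense, the other antipode (both are available) is used and nothing else changes.

Shorthand: T6 = (2R)-3,7,8-tris(benzyloxy)-2-[4-(benzyloxy)phenyl]-4-[(tert-butyldimethylsilyl)oxy]chroman-6-yl with the 2-aryl, 3-benzyloxy and 4-silyloxy groups all cis (the chroman of compound 15).

**Route**

Step 1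
Reactants: 1 2,3,4-trihydroxybenzaldehyde
Product: 2 3,4-bis(benzyloxy)-2-hydroxybenzaldehyde
Conditions: BnBr (2.1 equiv), K2CO3, DMF, rt
Reagents that add atoms: benzyl bromide, BrCc1ccccc1
Why: Williamson etherification in which the 2-hydroxyl, hydrogen-bonded to the formyl group, is the least nucleophilic, so two equivalents of benzyl bromide should alkylate only O4 and O3.

Step 2
Reactants: 2 3,4-bis(benzyloxy)-2-hydroxybenzaldehyde
Product: 3 2-(allyloxy)-3,4-bis(benzyloxy)benzaldehyde
Conditions: allyl bromide, K2CO3, DMF, 60 °C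
Reagents that add atoms: allyl bromide, C=CCBr
Why: Williamson etherification of the remaining chelated phenol under more forcing conditions masks the future O1 of unit T as an allyl ether that is orthogonal to benzyl and silyl ethers.

Step 3
Reactants: 4 (S)-4-benzyl-1,3-oxazolidine-2-thione; 5 (benzyloxy)acetyl chloride
Product: 6 (S)-4-benzyl-3-[(benzyloxy)acetyl]-1,3-oxazolidine-2-thione
Conditions: Et3N, CH2Cl2, 0 °C to rt
Reagents that add atoms: none
Why: N-acylation of the oxazolidinethione by the acid chloride is the standard entry to glycolyl auxiliaries of the Crimmins type.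

Step 4
Reactants: 6 (S)-4-benzyl-3-[(benzyloxy)acetyl]-1,3-oxazolidine-2-thione; 3 2-(allyloxy)-3,4-bis(benzyloxy)benzaldehyde
Product: 8 (S)-4-benzyl-3-{(2R,3R)-3-[2-(allyloxy)-3,4-bis(benzyloxy)phenyl]-2-(benzyloxy)-3-hydroxypropanoyl}-1,3-oxazolidine-2-thione (2,3-anti), via chlorotitanium enolate 7 (not isolated)
Conditions: TiCl4, i-Pr2NEt, CH2Cl2, −78 °C; then 3 precomplexed with TiCl4, −78 to −40 °C
Reagents that add atoms: none
Why: Crimmins anti-selective glycolate aldol, in which the chlorotitanium Z-enolate adds through an open transition state to the TiCl4-activated aldehyde, the auxiliary fixing the enolate face and the open geometry giving the anti (erythro) pair that becomes the cis C3/C4 diol of unit T.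

Step 5
Reactants: 8 anti aldol adduct
Product: 9 (2R,3R)-3-[2-(allyloxy)-3,4-bis(benzyloxy)phenyl]-2-(benzyloxy)-3-hydroxy-N-methoxy-N-methylpropanamide
Conditions: MeNHOMe·HCl, imidazole, CH2Cl2, rt
Reagents that add atoms: N,O-dimethylhydroxylamine hydrochloride, Cl.CNOC
Why: Aminolysis of the activated N-acyl oxazolidinethione gives the Weinreb amide without touching either stereocentre and returns the auxiliary.

Step 6
Reactants: 9 hydroxy Weinreb amide
Product: 10 (2R,3R)-3-[2-(allyloxy)-3,4-bis(benzyloxy)phenyl]-2-(benzyloxy)-3-[(tert-butyldimethylsilyl)oxy]-N-methoxy-N-methylpropanamide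
Conditions: TBSOTf, 2,6-lutidine, CH2Cl2, −78 to 0 °C
Reagents that add atoms: tert-butyldimethylsilyl triflate, CC(C)(C)[Si](C)(C)OS(=O)(=O)C(F)(F)F
Why: Silylation of the benzylic alcohol blocks retro-aldol cleavage and later activation of this oxygen, and being non-chelating it leaves the benzyloxy group to direct step 8.

Step 7
Reactants: 10 silyloxy Weinreb amide; 11 4-(benzyloxy)phenylmagnesium bromide
Product: 12 (2R,3R)-3-[2-(allyloxy)-3,4-bis(benzyloxy)phenyl]-2-(benzyloxy)-1-[4-(benzyloxy)phenyl]-3-[(tert-butyldimethylsilyl)oxy]propan-1-one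
Conditions: THF, 0 °C to rt; aq. NH4Cl
Reagents that add atoms: none
Why: Weinreb ketone synthesis, in which the magnesium chelate of the tetrahedral adduct survives until quench, so addition stops at the ketone and the alpha centre is not epimerised.

Step 8
Reactants: 12 aryl ketone
Product: 13 (1S,2S,3R)-3-[2-(allyloxy)-3,4-bis(benzyloxy)phenyl]-2-(benzyloxy)-1-[4-(benzyloxy)phenyl]-3-[(tert-butyldimethylsilyl)oxy]propan-1-ol (1,2-anti-2,3-anti)
Conditions: Zn(BH4)2, Et2O, −30 to 0 °C
Reagents that add atoms: none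
Why: Chelation-controlled (Cram chelate) reduction, in which zinc bridges the carbonyl and the alpha-benzyloxy oxygen and hydride arrives on the face away from the silyloxybenzyl group, should give the 1,2-anti alcohol.

Step 9
Reactants: 13 allyl ether alcohol
Product: 14 (1S,2S,3R)-3-[3,4-bis(benzyloxy)-2-hydroxyphenyl]-2-(benzyloxy)-1-[4-(benzyloxy)phenyl]-3-[(tert-butyldimethylsilyl)oxy]propan-1-ol
Conditions: Pd(PPh3)4 (5 mol%), morpholine, THF, rt
Reagents that add atoms: none
Why: Tsuji–Trost deallylation, in which zerovalent palladium ionises the aryl allyl ether and morpholine traps the allyl group, frees only the phenol.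

Step 10
Reactants: 14 phenol alcohol
Product: 15 (2R,3S,4R)-3,7,8-tris(benzyloxy)-2-[4-(benzyloxy)phenyl]-4-[(tert-butyldimethylsilyl)oxy]chroman (2,3-cis-3,4-cis; protected unit T)
Conditions: PPh3, DIAD, toluene, 0 °C to rt
Reagents that add atoms: none
Why: Intramolecular Mitsunobu etherification (6-exo-tet), a closure precedented for flavan-3-ols, in which the phenoxide displaces the oxyphosphonium at the benzylic carbon with inversion and so turns the anti alcohol into the 2,3-cis chroman.

Step 11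
Reactants: 15 protected unit T
Product: 16 6-bromo derivative of 15 (T6–Br)
Conditions: NBS, CH2Cl2, −20 to 0 °C, dark
Reagents that add atoms: N-bromosuccinimide, O=C1CCC(=O)N1Br
Why: Electrophilic aromatic bromination should go to C6, the only ring A position that is both para to O1 and ortho to the 7-benzyloxy group, while C5 is shielded by the C4 substituent.

Step 12
Reactants: 16 T6–Br; 2 3,4-bis(benzyloxy)-2-hydroxybenzaldehyde
Product: 19 (T6)[3,4-bis(benzyloxy)-2-hydroxyphenyl]methanol (both carbinol epimers), via aryllithium 17 (not isolated), via sodium phenoxide 18 (not isolated)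
Conditions: 16, n-BuLi, THF, −78 °C; then 18 (from 2, NaH, THF, 0 °C), −78 to −20 °C; aq. NH4Cl
Reagents that add atoms: none
Why: Bromine–lithium exchange followed by 1,2-addition of the aryllithium to the aldehyde, whose phenol is masked as its phenoxide; the carbinol configuration is irrelevant because the centre becomes planar in step 15.

Step 13
Reactants: 19 ortho-hydroxy benzhydrol
Product: 20 2,3-bis(benzyloxy)-6-[(T6)(4-methylbenzenesulfonyl)methyl]phenol (both epimers at the sulfonyl carbon)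
Conditions: p-TolSO2H, CH2Cl2, 4 Å molecular sieves, rt
Reagents that add atoms: p-toluenesulfinic acid, Cc1ccc(cc1)S(=O)O
Why: Acid-promoted ionisation of the doubly activated benzhydrol and capture of the cation by sulfinate at sulfur is the usual preparation of 2-(arylsulfonylmethyl)phenols, and the acid is too weak to disturb the silyl or benzyl ethers.

Step 14
Reactants: 5 (benzyloxy)acetyl chloride; 21 4-nitrophenol
Product: 22 4-nitrophenyl (benzyloxy)acetate
Conditions: Et3N, CH2Cl2, 0 °C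
Reagents that add atoms: none
Why: Acylation of the phenol gives the activated aryl ester needed for acyl transfer to the carbene.

Step 15
Reactants: 20 sulfone; 22 4-nitrophenyl (benzyloxy)acetate
Product: 25 3,7,8-tris(benzyloxy)-4-(T6)-3,4-dihydrocoumarin with the 3-benzyloxy group trans to the 4-aryl group and C4 configured as C4 of unit E in the target, via ortho-quinone methide 23 (not isolated), via C3-epimeric lactone 24 (not isolated)
Conditions: (5aR,10bS)-2-mesityl-5a,10b-dihydro-4H,6H-indeno[2,1-b][1,2,4]triazolo[4,3-d][1,4]oxazin-2-ium tetrafluoroborate (20 mol%), Cs2CO3, 4 Å molecular sieves, THF, 0 °C to rt; then DBU, rt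
Reagents that add atoms: none
Why: Cs2CO3 deprotonates the phenol of 20, which expels p-toluenesulfinate to give the planar quinone methide 23 so that both sulfone epimers converge, while the carbene is acylated by 22 and the acyl azolium is deprotonated to the benzyloxy-substituted azolium enolate, which adds through its alpha carbon to the methide carbon (C3–C4) before the phenoxide attacks the acyl azolium (O1–C2) and releases the carbene. The closest known reaction is the carbene-catalysed formal [4+2] annulation of ester-derived azolium enolates with ortho-quinone methides generated in situ from 2-(arylsulfonylmethyl)phenols to give 3,4-dihydrocoumarins. Ring C of unit E closes as a six-membered lactone by 6-exo-trig acyl substitution of the phenoxide at the acyl azolium carbonyl, the overall Michael addition–lactonisation being equivalent to an inverse-demand hetero-Diels–Alder reaction. C4 is set by the chiral triazolylidene, which shields one face of the enolate and thereby selects the face of the methide carbon that is attacked, and C3 is set afterwards under thermodynamic control when DBU equilibrates the alpha-benzyloxy lactone 24 to the isomer with the 3-benzyloxy and 4-aryl groups trans. The step needs catalyst control to outweigh any bias from the stereocentres of unit T and needs C-alkylation at the methide carbon: the first is favoured because those centres lie five bonds away across the flat ring A, the second because the quinone methide is strongly polarised by its carbonyl and two benzyloxy groups.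

Step 16
Reactants: 25 trans lactone
Product: 26 2-(benzyloxy)-3-[3,4-bis(benzyloxy)-2-hydroxyphenyl]-N-methoxy-N-methyl-3-(T6)propanamide (stereocentres as in 25)
Conditions: MeNHOMe·HCl, AlMe3, CH2Cl2, 0 °C to rt; aq. potassium sodium tartrate
Reagents that add atoms: N,O-dimethylhydroxylamine hydrochloride, Cl.CNOC
Why: Weinreb aminolysis of the aryl lactone by the dimethylaluminium amide cleaves the acyl C–O bond and frees the ring A phenol without enolising C3.

Step 17
Reactants: 26 phenolic Weinreb amide; 27 4-bromo-1,2-bis(benzyloxy)benzene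
Product: 29 2-(benzyloxy)-3-[3,4-bis(benzyloxy)-2-hydroxyphenyl]-1-[3,4-bis(benzyloxy)phenyl]-3-(T6)propan-1-one (stereocentres as in 25), via aryllithium 28 (not isolated)
Conditions: 26, LiN(SiMe3)2 (1.05 equiv), THF, −78 °C; then 28 (from 27, n-BuLi, THF, −78 °C), −78 °C; cold aq. NH4Cl
Reagents that add atoms: none
Why: Weinreb ketone synthesis on the lithium phenoxide, where the chelated tetrahedral adduct prevents the double addition that direct attack on the lactone would risk.

Step 18
Reactants: 29 aryl ketone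
Product: 30 (1S)-2-(benzyloxy)-3-[3,4-bis(benzyloxy)-2-hydroxyphenyl]-1-[3,4-bis(benzyloxy)phenyl]-3-(T6)propan-1-ol with the new hydroxyl anti to the 2-benzyloxy group
Conditions: Zn(BH4)2 (excess), Et2O/CH2Cl2, −40 to −10 °C
Reagents that add atoms: none
Why: Chelation-controlled reduction as in step 8, in which the zinc chelate between the ketone and the alpha-benzyloxy oxygen exposes the face away from the diarylmethyl group and should give the 1,2-anti alcohol.

Step 19
Reactants: 30 anti alcohol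
Product: 31 (2R)-3,7,8-tris(benzyloxy)-2-[3,4-bis(benzyloxy)phenyl]-4-(T6)chroman with 2,3-cis-3,4-trans configuration (fully protected target)
Conditions: PPh3, DIAD, toluene, 0 °C to rt
Reagents that add atoms: none
Why: Intramolecular Mitsunobu etherification (6-exo-tet) re-forms the O1–C2 bond of ring C of unit E with inversion at C2, converting the anti alcohol into the 2,3-cis flavan.

Step 20
Reactants: 31 fully protected target
Product: 32 the C4 alcohol of unit T obtained from 31 by loss of the silyl group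
Conditions: Bu4NF, AcOH, THF, 0 °C to rt
Reagents that add atoms: none
Why: Fluoride-mediated silyl ether cleavage, buffered with acetic acid so that neither alkoxide nor strong acid reaches the ionisable benzylic C4 oxygen.

Step 21
Reactants: 32 nona-O-benzyl ether
Product: 33 target CNP0174688.1
Conditions: H2 (1 atm), Pd(OH)2/C, EtOAc/MeOH, rt, short reaction time
Reagents that add atoms: none
Why: Hydrogenolysis of the nine benzyl ethers under neutral conditions should leave the chroman C2–O1 bonds and the C4–C6 diarylmethine bond intact, as in the deprotection of benzylated proanthocyanidins.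

**Compound list**

1 | 2,3,4-trihydroxybenzaldehyde | O=Cc1ccc(O)c(O)c1O | starting material
2 | 3,4-bis(benzyloxy)-2-hydroxybenzaldehyde | O=Cc1ccc(OCc2ccccc2)c(OCc2ccccc2)c1O | intermediate
3 | 2-(allyloxy)-3,4-bis(benzyloxy)benzaldehyde | O=Cc1ccc(OCc2ccccc2)c(OCc2ccccc2)c1OCC=C | intermediate
4 | (S)-4-benzyl-1,3-oxazolidine-2-thione | S=C1N[C@@H](Cc2ccccc2)CO1 | starting material
5 | (benzyloxy)acetyl chloride | O=C(Cl)COCc1ccccc1 | starting material
6 | (S)-4-benzyl-3-[(benzyloxy)acetyl]-1,3-oxazolidine-2-thione | S=C1OC[C@H](Cc2ccccc2)N1C(=O)COCc1ccccc1 | intermediate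
7 | trichlorotitanium (Z)-enolate of 6 | Cl[Ti](Cl)(Cl)O/C(N1C(=S)OC[C@@H]1Cc1ccccc1)=C\OCc1ccccc1 | intermediate (not isolated)
8 | (S)-4-benzyl-3-{(2R,3R)-3-[2-(allyloxy)-3,4-bis(benzyloxy)phenyl]-2-(benzyloxy)-3-hydroxypropanoyl}-1,3-oxazolidine-2-thione | C=CCOc1c(ccc(OCc2ccccc2)c1OCc1ccccc1)[C@@H](O)[C@@H](OCc1ccccc1)C(=O)N1C(=S)OC[C@@H]1Cc1ccccc1 | intermediate
9 | (2R,3R)-3-[2-(allyloxy)-3,4-bis(benzyloxy)phenyl]-2-(benzyloxy)-3-hydroxy-N-methoxy-N-methylpropanamide | C=CCOc1c(ccc(OCc2ccccc2)c1OCc1ccccc1)[C@@H](O)[C@@H](OCc1ccccc1)C(=O)N(C)OC | intermediate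
10 | (2R,3R)-3-[2-(allyloxy)-3,4-bis(benzyloxy)phenyl]-2-(benzyloxy)-3-[(tert-butyldimethylsilyl)oxy]-N-methoxy-N-methylpropanamide | C=CCOc1c(ccc(OCc2ccccc2)c1OCc1ccccc1)[C@@H](O[Si](C)(C)C(C)(C)C)[C@@H](OCc1ccccc1)C(=O)N(C)OC | intermediate
11 | 4-(benzyloxy)phenylmagnesium bromide (THF solution) | Br[Mg]c1ccc(OCc2ccccc2)cc1 | starting material
12 | (2R,3R)-3-[2-(allyloxy)-3,4-bis(benzyloxy)phenyl]-2-(benzyloxy)-1-[4-(benzyloxy)phenyl]-3-[(tert-butyldimethylsilyl)oxy]propan-1-one | C=CCOc1c(ccc(OCc2ccccc2)c1OCc1ccccc1)[C@@H](O[Si](C)(C)C(C)(C)C)[C@@H](OCc1ccccc1)C(=O)c1ccc(OCc2ccccc2)cc1 | intermediate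
13 | (1S,2S,3R)-3-[2-(allyloxy)-3,4-bis(benzyloxy)phenyl]-2-(benzyloxy)-1-[4-(benzyloxy)phenyl]-3-[(tert-butyldimethylsilyl)oxy]propan-1-ol | C=CCOc1c(ccc(OCc2ccccc2)c1OCc1ccccc1)[C@@H](O[Si](C)(C)C(C)(C)C)[C@@H](OCc1ccccc1)[C@@H](O)c1ccc(OCc2ccccc2)cc1 | intermediate
14 | (1S,2S,3R)-3-[3,4-bis(benzyloxy)-2-hydroxyphenyl]-2-(benzyloxy)-1-[4-(benzyloxy)phenyl]-3-[(tert-butyldimethylsilyl)oxy]propan-1-ol | Oc1c(ccc(OCc2ccccc2)c1OCc1ccccc1)[C@@H](O[Si](C)(C)C(C)(C)C)[C@@H](OCc1ccccc1)[C@@H](O)c1ccc(OCc2ccccc2)cc1 | intermediate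
15 | (2R,3S,4R)-3,7,8-tris(benzyloxy)-2-[4-(benzyloxy)phenyl]-4-[(tert-butyldimethylsilyl)oxy]chroman (all-cis; T6–H) | C(c5ccccc5)Oc1ccc([C@H]2Oc3c(ccc(OCc4ccccc4)c3OCc3ccccc3)[C@@H](O[Si](C)(C)C(C)(C)C)[C@H]2OCc2ccccc2)cc1 | intermediate
16 | 6-bromo derivative of 15 (T6–Br) | C(c5ccccc5)Oc1ccc([C@H]2Oc3c(cc(Br)c(OCc4ccccc4)c3OCc3ccccc3)[C@@H](O[Si](C)(C)C(C)(C)C)[C@H]2OCc2ccccc2)cc1 | intermediate
17 | 6-lithio derivative of 15 (T6–Li) | C(c5ccccc5)Oc1ccc([C@H]2Oc3c(cc([Li])c(OCc4ccccc4)c3OCc3ccccc3)[C@@H](O[Si](C)(C)C(C)(C)C)[C@H]2OCc2ccccc2)cc1 | intermediate (not isolated)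
18 | sodium 2,3-bis(benzyloxy)-6-formylphenoxide | [Na+].[O-]c1c(C=O)ccc(OCc2ccccc2)c1OCc1ccccc1 | intermediate (not isolated)
19 | (T6)[3,4-bis(benzyloxy)-2-hydroxyphenyl]methanol, both carbinol epimers | C(c5ccccc5)Oc1ccc([C@H]2Oc3c(cc(C(O)c4ccc(OCc6ccccc6)c(OCc6ccccc6)c4O)c(OCc4ccccc4)c3OCc3ccccc3)[C@@H](O[Si](C)(C)C(C)(C)C)[C@H]2OCc2ccccc2)cc1 | intermediate
20 | 2,3-bis(benzyloxy)-6-[(T6)(4-methylbenzenesulfonyl)methyl]phenol, both epimers | C(c5ccccc5)Oc1ccc([C@H]2Oc3c(cc(C(c4ccc(OCc6ccccc6)c(OCc6ccccc6)c4O)S(=O)(=O)c4ccc(C)cc4)c(OCc4ccccc4)c3OCc3ccccc3)[C@@H](O[Si](C)(C)C(C)(C)C)[C@H]2OCc2ccccc2)cc1 | intermediate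
21 | 4-nitrophenol | O=[N+]([O-])c1ccc(O)cc1 | starting material
22 | 4-nitrophenyl (benzyloxy)acetate | O=C(COCc1ccccc1)Oc1ccc(cc1)[N+](=O)[O-] | intermediate
23 | 2,3-bis(benzyloxy)-6-[(T6)methylidene]cyclohexa-2,4-dien-1-one (ortho-quinone methide) | C(c5ccccc5)Oc1ccc([C@H]2Oc3c(cc(C=C4C=CC(OCc6ccccc6)=C(OCc6ccccc6)C4=O)c(OCc4ccccc4)c3OCc3ccccc3)[C@@H](O[Si](C)(C)C(C)(C)C)[C@H]2OCc2ccccc2)cc1 | intermediate (not isolated)
24 | 3,7,8-tris(benzyloxy)-4-(T6)-3,4-dihydrocoumarin, C3-epimer mixture with C4 as in 25 | C(c5ccccc5)Oc1ccc([C@H]2Oc3c(cc([C@H]4c5ccc(OCc6ccccc6)c(OCc6ccccc6)c5OC(=O)C4OCc4ccccc4)c(OCc4ccccc4)c3OCc3ccccc3)[C@@H](O[Si](C)(C)C(C)(C)C)[C@H]2OCc2ccccc2)cc1 | intermediate (not isolated)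
25 | 3,7,8-tris(benzyloxy)-4-(T6)-3,4-dihydrocoumarin, 3,4-trans, C4 as in unit E of the target | C(c5ccccc5)Oc1ccc([C@H]2Oc3c(cc([C@H]4c5ccc(OCc6ccccc6)c(OCc6ccccc6)c5OC(=O)[C@@H]4OCc4ccccc4)c(OCc4ccccc4)c3OCc3ccccc3)[C@@H](O[Si](C)(C)C(C)(C)C)[C@H]2OCc2ccccc2)cc1 | intermediate
26 | 2-(benzyloxy)-3-[3,4-bis(benzyloxy)-2-hydroxyphenyl]-N-methoxy-N-methyl-3-(T6)propanamide, stereocentres as in 25 | C(c5ccccc5)Oc1ccc([C@H]2Oc3c(cc([C@@H](c4ccc(OCc6ccccc6)c(OCc6ccccc6)c4O)[C@@H](OCc4ccccc4)C(=O)N(C)OC)c(OCc4ccccc4)c3OCc3ccccc3)[C@@H](O[Si](C)(C)C(C)(C)C)[C@H]2OCc2ccccc2)cc1 | intermediate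
27 | 4-bromo-1,2-bis(benzyloxy)benzene | Brc1ccc(OCc2ccccc2)c(OCc2ccccc2)c1 | starting material
28 | 3,4-bis(benzyloxy)phenyllithium | [Li]c1ccc(OCc2ccccc2)c(OCc2ccccc2)c1 | intermediate (not isolated)
29 | 2-(benzyloxy)-3-[3,4-bis(benzyloxy)-2-hydroxyphenyl]-1-[3,4-bis(benzyloxy)phenyl]-3-(T6)propan-1-one, stereocentres as in 25 | C(c5ccccc5)Oc1ccc([C@H]2Oc3c(cc([C@@H](c4ccc(OCc6ccccc6)c(OCc6ccccc6)c4O)[C@@H](OCc4ccccc4)C(=O)c4ccc(OCc6ccccc6)c(OCc6ccccc6)c4)c(OCc4ccccc4)c3OCc3ccccc3)[C@@H](O[Si](C)(C)C(C)(C)C)[C@H]2OCc2ccccc2)cc1 | intermediate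
30 | (1S)-2-(benzyloxy)-3-[3,4-bis(benzyloxy)-2-hydroxyphenyl]-1-[3,4-bis(benzyloxy)phenyl]-3-(T6)propan-1-ol, 1,2-anti | C(c5ccccc5)Oc1ccc([C@H]2Oc3c(cc([C@@H](c4ccc(OCc6ccccc6)c(OCc6ccccc6)c4O)[C@@H](OCc4ccccc4)[C@@H](O)c4ccc(OCc6ccccc6)c(OCc6ccccc6)c4)c(OCc4ccccc4)c3OCc3ccccc3)[C@@H](O[Si](C)(C)C(C)(C)C)[C@H]2OCc2ccccc2)cc1 | intermediate
31 | (2R)-3,7,8-tris(benzyloxy)-2-[3,4-bis(benzyloxy)phenyl]-4-(T6)chroman, 2,3-cis-3,4-trans | C(c5ccccc5)Oc1ccc([C@H]2Oc3c(cc([C@H]4c5ccc(OCc6ccccc6)c(OCc6ccccc6)c5O[C@H](c5ccc(OCc6ccccc6)c(OCc6ccccc6)c5)[C@@H]4OCc4ccccc4)c(OCc4ccccc4)c3OCc3ccccc3)[C@@H](O[Si](C)(C)C(C)(C)C)[C@H]2OCc2ccccc2)cc1 | intermediate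
32 | 31 with the C4 hydroxyl of unit T free (nona-O-benzyl target) | C(c5ccccc5)Oc1ccc([C@H]2Oc3c(cc([C@H]4c5ccc(OCc6ccccc6)c(OCc6ccccc6)c5O[C@H](c5ccc(OCc6ccccc6)c(OCc6ccccc6)c5)[C@@H]4OCc4ccccc4)c(OCc4ccccc4)c3OCc3ccccc3)[C@@H](O)[C@H]2OCc2ccccc2)cc1 | intermediate
33 | CNP0174688.1 | Oc1ccc([C@H]2Oc3c(cc([C@H]4c5ccc(O)c(O)c5O[C@H](c5ccc(O)c(O)c5)[C@@H]4O)c(O)c3O)[C@@H](O)[C@H]2O)cc1 | target

**Totals and risks**

Total step count: 21. Longest linear sequence: 19 steps (steps 1, 2, 4–13 and 15–21).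

Steps most likely to fail:

Step 15. The benzyloxy-substituted azolium enolate may form slowly and add with poor face control, so that the quinone methide is lost to 4-nitrophenoxide addition or dimerisation, or the C3/C4 ratio cannot be driven to trans by DBU. The fallback sets out from 20 and introduces the C3 oxygen after the annulation. The same carbene catalysis with commercial 4-nitrophenyl acetate (an unsubstituted azolium enolate, which creates only the C4 centre) should give 7,8-bis(benzyloxy)-4-(T6)-3,4-dihydrocoumarin F4. Its potassium enolate (KN(SiMe3)2, THF, −78 °C) is hydroxylated with 2-(phenylsulfonyl)-3-phenyloxaziridine on the face away from the C4 aryl group to give the trans 3-hydroxy lactone F5. Benzylation with BnBr and Ag2O comes back to the route at 25.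

Step 4. The titanium aldol may suffer poor anti/syn discrimination or slow addition to the electron-rich ortho-alkoxy benzaldehyde, with benzyl ether cleavage on long exposure to TiCl4. The fallback sets out from 5 and 3 and uses a chiral Lewis acid in place of the auxiliary. Ethanethiol and Et3N convert 5 into S-ethyl (benzyloxy)ethanethioate F1, and LiN(i-Pr)2 with Me3SiCl gives (Z)-2-(benzyloxy)-1-(ethylsulfanyl)-1-(trimethylsilyloxy)ethene F2. Mukaiyama aldol addition of F2 to 3 with Sn(OTf)2 (divalent tin), a proline-derived chiral diamine and Bu2Sn(OAc)2 in CH2Cl2 at −78 °C should give the anti thioester S-ethyl (2R,3R)-3-[2-(allyloxy)-3,4-bis(benzyloxy)phenyl]-2-(benzyloxy)-3-hydroxypropanethioate F3. Aminolysis with MeNHOMe·HCl and i-PrMgCl comes back to the route at 9.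

Step 21. Once the 7-hydroxyl of unit T is freed, the para benzylic C4 hydroxyl may ionise on the catalyst and be lost by hydrogenolysis, and the crowded 8-benzyl ethers may cleave slowly. The fallback sets out from 31 and reverses the order of the two deprotections. Hydrogenolysis of 31 (H2, Pd(OH)2/C, EtOAc/MeOH) with the C4 oxygen still silylated gives the 4-O-(tert-butyldimethylsilyl) polyphenol F6. The silyl ether is then cleaved with HF·pyridine buffered with pyridine in THF at 0 °C, arriving at 33.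

**Further compounds**

F1 | step 4 | S-ethyl (benzyloxy)ethanethioate | CCSC(=O)COCc1ccccc1
F2 | step 4 | (Z)-2-(benzyloxy)-1-(ethylsulfanyl)-1-(trimethylsilyloxy)ethene | CCS/C(O[Si](C)(C)C)=C\OCc1ccccc1
F3 | step 4 | S-ethyl (2R,3R)-3-[2-(allyloxy)-3,4-bis(benzyloxy)phenyl]-2-(benzyloxy)-3-hydroxypropanethioate | C=CCOc1c(ccc(OCc2ccccc2)c1OCc1ccccc1)[C@@H](O)[C@@H](OCc1ccccc1)C(=O)SCC
F4 | step 15 | 7,8-bis(benzyloxy)-4-(T6)-3,4-dihydrocoumarin, C4 as in 25 | C(c5ccccc5)Oc1ccc([C@H]2Oc3c(cc([C@H]4c5ccc(OCc6ccccc6)c(OCc6ccccc6)c5OC(=O)C4)c(OCc4ccccc4)c3OCc3ccccc3)[C@@H](O[Si](C)(C)C(C)(C)C)[C@H]2OCc2ccccc2)cc1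
F5 | step 15 | 7,8-bis(benzyloxy)-3-hydroxy-4-(T6)-3,4-dihydrocoumarin, 3,4-trans | C(c5ccccc5)Oc1ccc([C@H]2Oc3c(cc([C@H]4c5ccc(OCc6ccccc6)c(OCc6ccccc6)c5OC(=O)[C@@H]4O)c(OCc4ccccc4)c3OCc3ccccc3)[C@@H](O[Si](C)(C)C(C)(C)C)[C@H]2OCc2ccccc2)cc1
F6 | step 21 | target carrying a tert-butyldimethylsilyl ether on the C4 oxygen of unit T | Oc1ccc([C@H]2Oc3c(cc([C@H]4c5ccc(O)c(O)c5O[C@H](c5ccc(O)c(O)c5)[C@@H]4O)c(O)c3O)[C@@H](O[Si](C)(C)C(C)(C)C)[C@H]2O)cc1
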